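**Plan**
- Cuts (labdane numbering): C8=C17 and C9–C11 (methylene carbon and side chain taken off a ring-B vinyl sulfone), then C7–C8 (opens ring B), then C9–C10 (vinyl sulfone carbon off the tertiary C10), last C4–C5 and C10–O of a bromolactone (ring A back to homogeranic acid).
- Forward: ring A arises first by enantioselective bromonium cyclization; the lactone oxygen on C10 is exchanged for the C9=C8 vinyl sulfone by radical alkenylation; ring B then closes at C7–C8 and, in the same flask, the linalool-derived chain (on C9) and C17 (on C8) are joined.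
- Enabling feature: C10 is quaternary and carries its vinyl sulfone equatorial, trans to the equatorial 2-bromoethyl arm on C5 of chair ring A. C8 can therefore be lithiated with no allylic proton loss and lies within reach of C7; the C8 sulfone then activates C9 and finally leaves to unveil C8=C17.
- Stereochemistry: C3, C5 and C10 come from the chair-like bromonium cyclization of the E-alkene (absolute sense from the chiral catalyst; C10 kept by equatorial radical capture). C9 comes from axial attack anti to the axial C10 methyl on ring B. C13 comes from (R)-linalool.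

Key step: step 10

The catalyst enantiomer of step 1 is chosen to give (3aR,5R,7aR)-2.

Step 1
Reactants: 1 (3E)-4,8-dimethylnona-3,7-dienoic acid (homogeranic acid)
Product: 2 (3aR,5R,7aR)-5-bromo-4,4,7a-trimethylhexahydro-1-benzofuran-2(3H)-one (trans-fused bromolactone; Br equatorial)
Conditions: DBDMH (0.55 equiv), 3,3'-bis(2,4,6-triisopropylphenyl)-1,1'-binaphthyl-2,2'-diyl N-(trifluoromethylsulfonyl)thiophosphoramide (10 mol%; the antipode that gives 2 as drawn), toluene/CH2Cl2, −78 °C
Reagents that add atoms: 1,3-dibromo-5,5-dimethylhydantoin (DBDMH), CC1(C)N(Br)C(=O)N(Br)C1=O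
Why: Catalytic asymmetric bromonium-induced polyene cyclization, in which the chiral Lewis base delivers Br+ to one face of the terminal alkene and the chair-like cation–olefin closure, ended by the carboxyl oxygen adding anti across the E-alkene, should set Br equatorial at C3, H5 axial and the C10 methyl axial and trans to H5.

Step 2
Reactants: 2 (3aR,5R,7aR)-5-bromo-4,4,7a-trimethylhexahydro-1-benzofuran-2(3H)-one
Product: 3 (1R,2R,4R)-4-bromo-2-(2-hydroxyethyl)-1,3,3-trimethylcyclohexan-1-ol
Conditions: LiBH4, THF, 0 °C to rt; H2O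
Reagents that add atoms: none
Why: Hydride reduction of the lactone to the 1,4-diol should leave the hindered equatorial secondary bromide alone, since it has neither backside access nor an anti-periplanar hydrogen.

Step 3
Reactants: 3 (1R,2R,4R)-4-bromo-2-(2-hydroxyethyl)-1,3,3-trimethylcyclohexan-1-ol
Product: 4 (1R,2R,4R)-4-bromo-2-[2-(tert-butyldimethylsilyloxy)ethyl]-1,3,3-trimethylcyclohexan-1-ol
Conditions: TBSCl, imidazole, DMF, 0 °C
Reagents that add atoms: tert-butyldimethylsilyl chloride, CC(C)(C)[Si](C)(C)Cl
Why: Chemoselective silyl ether formation at the primary alcohol, chosen over sulfonylation or halogenation because an activated primary carbon would be captured by the tertiary hydroxyl to give the bicyclic ether.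

Step 4
Reactants: 4 (1R,2R,4R)-4-bromo-2-[2-(tert-butyldimethylsilyloxy)ethyl]-1,3,3-trimethylcyclohexan-1-ol
Product: 6 cesium (1R,2R,4R)-4-bromo-2-[2-(tert-butyldimethylsilyloxy)ethyl]-1,3,3-trimethylcyclohexyl oxalate, via methyl oxalate 5 (not isolated)
Conditions: ClC(O)CO2Me, Et3N, DMAP (cat), CH2Cl2, 0 °C; then CsOH (1.0 equiv), THF/H2O, rt
Reagents that add atoms: methyl chlorooxoacetate, COC(=O)C(=O)Cl; cesium hydroxide, [Cs+].[OH-]
Why: Acylation of the tertiary alcohol by the highly reactive chlorooxoacetate, followed by selective saponification of the unhindered methyl ester, should give the cesium half-oxalate that serves as the tertiary-radical precursor.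

Step 5
Reactants: 6 cesium (1R,2R,4R)-4-bromo-2-[2-(tert-butyldimethylsilyloxy)ethyl]-1,3,3-trimethylcyclohexyl oxalate; 7 (E)-1,2-bis(phenylsulfonyl)ethene
Product: 8 phenyl (E)-2-{(1R,2S,4R)-4-bromo-2-[2-(tert-butyldimethylsilyloxy)ethyl]-1,3,3-trimethylcyclohexyl}ethenyl sulfone
Conditions: 7 (1.5 equiv), Ir[dF(CF3)ppy]2(dtbbpy)PF6 (2 mol%), DME/DMF (3:1), H2O (10 equiv), blue LEDs, 60 °C
Reagents that add atoms: none
Why: Photoredox oxalate fragment coupling by radical addition–β-elimination, in which oxidation of the oxalate by the excited trivalent iridium complex and loss of two CO2 give the tertiary C10 radical, which adds to 7 and expels PhSO2• to give the E-vinyl sulfone; the C10–C9 bond should form equatorially, away from the syn-axial C4 methyl and trans to the C5 arm (as in radical polyene cyclizations to trans-decalins), which keeps the C10 methyl axial.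

Step 6
Reactants: 8 phenyl (E)-2-{(1R,2S,4R)-4-bromo-2-[2-(tert-butyldimethylsilyloxy)ethyl]-1,3,3-trimethylcyclohexyl}ethenyl sulfone
Product: 9 phenyl (E)-2-[(1R,2S,4R)-4-bromo-2-(2-bromoethyl)-1,3,3-trimethylcyclohexyl]ethenyl sulfone
Conditions: Ph3PBr2, CH2Cl2, 0 °C to rt
Reagents that add atoms: dibromotriphenylphosphorane, BrP(Br)(c1ccccc1)(c1ccccc1)c1ccccc1
Why: Direct conversion of a primary silyl ether into the bromide through the alkoxyphosphonium bromide (Appel-type substitution), which never frees an alcohol that could add to the vinyl sulfone.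

Step 7
Reactants: 10 (3R)-3,7-dimethylocta-1,6-dien-3-ol ((R)-linalool)
Product: 11 (5R)-5-ethenyl-5-methyloxolan-2-ol (lactol; both anomers)
Conditions: O3 (1 equiv), CH2Cl2, −78 °C; then PPh3
Reagents that add atoms: ozone, [O-][O+]=O
Why: Chemoselective ozonolysis of the electron-rich trisubstituted alkene in preference to the vinyl carbinol gives the hydroxy aldehyde, which closes to the lactol without touching C13.

Step 8
Reactants: 11 (5R)-5-ethenyl-5-methyloxolan-2-ol
Product: 12 (3R)-5-iodo-3-methylpent-1-en-3-yl formate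
Conditions: PhI(OAc)2, I2, CH2Cl2, visible light, rt
Reagents that add atoms: iodine, II
Why: Suárez alkoxy-radical fragmentation, in which the anomeric hypoiodite gives an alkoxy radical whose β-scission cuts the ring C–C bond, the primary radical takes up iodine and the tertiary oxygen is left as its formate.

Step 9
Reactants: 12 (3R)-5-iodo-3-methylpent-1-en-3-yl formate
Product: 13 (3R)-5-iodo-3-methylpent-1-en-3-ol
Conditions: K2CO3 (cat), MeOH, 0 °C
Reagents that add atoms: none
Why: Transesterification removes the formate under conditions too mild for substitution or elimination of the primary iodide.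

Step 10
Reactants: 9 phenyl (E)-2-[(1R,2S,4R)-4-bromo-2-(2-bromoethyl)-1,3,3-trimethylcyclohexyl]ethenyl sulfone; 13 (3R)-5-iodo-3-methylpent-1-en-3-ol; 14 (iodomethyl)trimethylsilane
Product: 19 (3R)-5-[(1R,4aS,6R,8aR)-6-bromo-5,5,8a-trimethyl-2-(phenylsulfonyl)-2-[(trimethylsilyl)methyl]decahydronaphthalen-1-yl]-3-methylpent-1-en-3-ol (both C2 epimers), via lithiated vinyl sulfone 15 (not isolated), via ring-B vinyl sulfone 16 (not isolated), via dilithio side-chain reagent 17 (not isolated), via lithiated adduct 18 (not isolated)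
Conditions: LiTMP (from 2,2,6,6-tetramethylpiperidine, n-BuLi), THF, −78 to −30 °C; then 17 (from 13, t-BuLi 3 equiv, Et2O, −78 °C), −78 to −40 °C; then 14, DMPU, −78 to 0 °C; aq NH4Cl
Reagents that add atoms: none
Why: LiTMP removes the C8 hydrogen of the E-vinyl sulfone (C10 is quaternary, so no allylic proton competes) and the α-sulfonylvinyllithium 15, whose C–Li bond is cis to C10, displaces the primary bromide at C7, forming the C7–C8 bond and ring B; the cyclic vinyl sulfone 16 then accepts the organolithium 17 at C9 and the resulting α-sulfonyl carbanion 18 is C-alkylated by 14. The closest known reactions are the alkylation of α-lithiated vinyl sulfones and the conjugate addition of organolithiums to cycloalkenyl sulfones with trapping of the α-sulfonyl carbanion (triply convergent vinyl sulfone couplings). Ring B closes in the 6-exo-tet mode with the C8=C9 bond inside the new ring, and the fusion is trans because the C5 and C10 arms are trans-diequatorial on ring A. The new stereocenter C9 is set by axial attack of 17 on the half-chair of ring B from the face opposite the axial C10 methyl, which places the side chain trans to that methyl and cis to H5; C8 forms as a mixture that step 11 erases, and C13 is carried in from 13. The step needs deprotonation instead of conjugate addition by the base (secured by the hindered amide), attack at the primary and not the equatorial neopentyl-type secondary bromide, and addition of 17 in preference to its protonation (tetramethylpiperidine is deprotonated only slowly at −78 °C).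

Step 11
Reactants: 19 (3R)-5-[(1R,4aS,6R,8aR)-6-bromo-5,5,8a-trimethyl-2-(phenylsulfonyl)-2-[(trimethylsilyl)methyl]decahydronaphthalen-1-yl]-3-methylpent-1-en-3-ol
Product: 20 (3R)-5-[(1S,4aS,6R,8aS)-6-bromo-5,5,8a-trimethyl-2-methylidenedecahydronaphthalen-1-yl]-3-methylpent-1-en-3-ol (target)
Conditions: Bu4NF (TBAF), THF, 60 °C
Reagents that add atoms: none
Why: Fluoride-induced β-elimination of a β-silyl sulfone (sulfone methylenation), in which fluoride attacks silicon and benzenesulfinate leaves, should unveil the exocyclic C8=C17 alkene from either C8 epimer without touching C9, the tertiary allylic alcohol or the equatorial bromide.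

**Compound list**
1 | (3E)-4,8-dimethylnona-3,7-dienoic acid (homogeranic acid) | CC(C)=CCC/C(C)=C/CC(=O)O | starting material
2 | (3aR,5R,7aR)-5-bromo-4,4,7a-trimethylhexahydro-1-benzofuran-2(3H)-one | O=C1C[C@@H]2C(C)(C)[C@H](Br)CC[C@@]2(C)O1 | intermediate
3 | (1R,2R,4R)-4-bromo-2-(2-hydroxyethyl)-1,3,3-trimethylcyclohexan-1-ol | OCC[C@@H]1C(C)(C)[C@H](Br)CC[C@@]1(C)O | intermediate
4 | (1R,2R,4R)-4-bromo-2-[2-(tert-butyldimethylsilyloxy)ethyl]-1,3,3-trimethylcyclohexan-1-ol | CC(C)(C)[Si](C)(C)OCC[C@@H]1C(C)(C)[C@H](Br)CC[C@@]1(C)O | intermediate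
5 | (1R,2R,4R)-4-bromo-2-[2-(tert-butyldimethylsilyloxy)ethyl]-1,3,3-trimethylcyclohexyl methyl oxalate | CC(C)(C)[Si](C)(C)OCC[C@@H]1C(C)(C)[C@H](Br)CC[C@@]1(C)OC(=O)C(=O)OC | intermediate
6 | cesium (1R,2R,4R)-4-bromo-2-[2-(tert-butyldimethylsilyloxy)ethyl]-1,3,3-trimethylcyclohexyl oxalate | CC(C)(C)[Si](C)(C)OCC[C@@H]1C(C)(C)[C@H](Br)CC[C@@]1(C)OC(=O)C(=O)[O-].[Cs+] | intermediate
7 | (E)-1,2-bis(phenylsulfonyl)ethene | O=S(=O)(/C=C/S(=O)(=O)c1ccccc1)c1ccccc1 | starting material
8 | phenyl (E)-2-{(1R,2S,4R)-4-bromo-2-[2-(tert-butyldimethylsilyloxy)ethyl]-1,3,3-trimethylcyclohexyl}ethenyl sulfone | CC(C)(C)[Si](C)(C)OCC[C@@H]1C(C)(C)[C@H](Br)CC[C@@]1(C)/C=C/S(=O)(=O)c1ccccc1 | intermediate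
9 | phenyl (E)-2-[(1R,2S,4R)-4-bromo-2-(2-bromoethyl)-1,3,3-trimethylcyclohexyl]ethenyl sulfone | BrCC[C@@H]1C(C)(C)[C@H](Br)CC[C@@]1(C)/C=C/S(=O)(=O)c1ccccc1 | intermediate
10 | (3R)-3,7-dimethylocta-1,6-dien-3-ol ((R)-linalool) | C=C[C@](C)(O)CCC=C(C)C | starting material
11 | (5R)-5-ethenyl-5-methyloxolan-2-ol (anomer mixture) | C=C[C@@]1(C)CCC(O)O1 | intermediate
12 | (3R)-5-iodo-3-methylpent-1-en-3-yl formate | C=C[C@](C)(OC=O)CCI | intermediate
13 | (3R)-5-iodo-3-methylpent-1-en-3-ol | C=C[C@](C)(O)CCI | intermediate
14 | (iodomethyl)trimethylsilane | C[Si](C)(C)CI | starting material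
15 | α-lithio derivative of 9 (lithium on the sulfonyl-bearing alkene carbon, cis to the ring) | BrCC[C@@H]1C(C)(C)[C@H](Br)CC[C@@]1(C)/C=C(\[Li])S(=O)(=O)c1ccccc1 | intermediate
16 | (4aS,6R,8aR)-6-bromo-5,5,8a-trimethyl-2-(phenylsulfonyl)-3,4,4a,5,6,7,8,8a-octahydronaphthalene | C1=C(S(=O)(=O)c3ccccc3)CC[C@@H]2C(C)(C)[C@H](Br)CC[C@]21C | intermediate
17 | lithium (3R)-5-lithio-3-methylpent-1-en-3-olate | C=C[C@](C)(O[Li])CC[Li] | intermediate
18 | C9 adduct of 16 and 17 as its α-sulfonyl carbanion (lithium at C8; lithium alkoxide) | C=C[C@](C)(O[Li])CC[C@H]1C([Li])(S(=O)(=O)c3ccccc3)CC[C@@H]2C(C)(C)[C@H](Br)CC[C@]21C | intermediate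
19 | (3R)-5-[(1R,4aS,6R,8aR)-6-bromo-5,5,8a-trimethyl-2-(phenylsulfonyl)-2-[(trimethylsilyl)methyl]decahydronaphthalen-1-yl]-3-methylpent-1-en-3-ol (both C2 epimers) | C=C[C@](C)(O)CC[C@H]1C(C[Si](C)(C)C)(S(=O)(=O)c3ccccc3)CC[C@@H]2C(C)(C)[C@H](Br)CC[C@]21C | intermediate
20 | (3R)-5-[(1S,4aS,6R,8aS)-6-bromo-5,5,8a-trimethyl-2-methylidenedecahydronaphthalen-1-yl]-3-methylpent-1-en-3-ol | C=C[C@](C)(O)CC[C@H]1C(=C)CC[C@@H]2C(C)(C)[C@H](Br)CC[C@]21C | target

Total steps: 11. Longest linear sequence: 8 steps (steps 1–6, 10, 11); the side-chain fragment takes 3 steps (7–9).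

**Steps most likely to fail**

1. Step 10. The α-sulfonylvinyllithium may add to unreacted 9, or be alkylated too slowly, so that ring B is not closed when the side-chain reagent arrives. The fallback closes the ring through an sp3 α-sulfonyl carbanion in a Michael-initiated ring closure with a traceless thiolate. Compound 9 is treated with PhSNa (THF/DMF, 0 °C to rt); reversible thiolate addition at C9 and 6-exo-tet alkylation of the α-sulfonyl carbanion at C7 should give the β-phenylthio sulfone F1. Oxidation with mCPBA (1 equiv, −78 °C) gives the sulfoxide F2. Its thermal syn-elimination (toluene, 80 °C) can only take the C8 hydrogen, since C10 has none, and gives the vinyl sulfone 16, now isolated. The route is rejoined at 16, which is carried through the second and third stages of step 10 (17, then 14).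

2. Step 1. The bromine transfer may show insufficient facial selectivity, or bromine may be captured by the alkene nearer the carboxyl group. The fallback is a two-step surrogate for the asymmetric bromonium cyclization. Compound 1 is cyclized with Hg(OTf)2 in the presence of the chiral bis(oxazoline) (S,S)-2,2'-(propane-2,2-diyl)bis(4-tert-butyl-4,5-dihydrooxazole), or its enantiomer if the sense requires. After exchange with KBr the organomercurial is isolated as the bromomercurio lactone F3. Bromodemercuration with Br2/LiBr in pyridine, which proceeds with retention at carbon, gives 2, where the route is rejoined.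

3. Step 5. The hindered oxalate may fragment slowly, and the tertiary radical may be lost by hydrogen abstraction or by oxidation to alkenes before it is trapped. The fallback generates the radical by metal-hydride hydrogen atom transfer and then dehydrogenates. Compound 4 is dehydrated with the Burgess reagent (toluene, 60 °C) to the exocyclic alkene F4 together with its endocyclic isomer F5; both give the same C10 radical. Fe(acac)3/PhSiH3 with phenyl vinyl sulfone (EtOH, rt) should give the saturated sulfone F6 by Markovnikov hydrogen atom transfer and Giese addition. Deprotonation (LDA, THF, −78 °C) and PhSeCl give the α-phenylseleno sulfone F7. H2O2 then delivers the E-vinyl sulfone 8 by selenoxide elimination, where the route is rejoined.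

**Further compounds**
F1 | step 10 | (4aS,6R,8aR)-6-bromo-5,5,8a-trimethyl-2-(phenylsulfonyl)-1-(phenylthio)decahydronaphthalene (C1/C2 isomers) | c1ccccc1SC1C(S(=O)(=O)c3ccccc3)CC[C@@H]2C(C)(C)[C@H](Br)CC[C@]21C
F2 | step 10 | sulfoxide of F1 (phenylsulfinyl at C1) | c1ccccc1S(=O)C1C(S(=O)(=O)c3ccccc3)CC[C@@H]2C(C)(C)[C@H](Br)CC[C@]21C
F3 | step 1 | (3aR,5R,7aR)-5-(bromomercurio)-4,4,7a-trimethylhexahydro-1-benzofuran-2(3H)-one | O=C1C[C@@H]2C(C)(C)[C@H]([Hg]Br)CC[C@@]2(C)O1
F4 | step 5 | tert-butyl{2-[(1S,3R)-3-bromo-2,2-dimethyl-6-methylidenecyclohexyl]ethoxy}dimethylsilane | CC(C)(C)[Si](C)(C)OCC[C@@H]1C(C)(C)[C@H](Br)CCC1=C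
F5 | step 5 | endocyclic isomer of F4 (2,6,6-trimethylcyclohex-2-enyl type) | CC(C)(C)[Si](C)(C)OCC[C@@H]1C(C)(C)[C@H](Br)CC=C1C
F6 | step 5 | phenyl 2-{(1S,2S,4R)-4-bromo-2-[2-(tert-butyldimethylsilyloxy)ethyl]-1,3,3-trimethylcyclohexyl}ethyl sulfone | CC(C)(C)[Si](C)(C)OCC[C@@H]1C(C)(C)[C@H](Br)CC[C@@]1(C)CCS(=O)(=O)c1ccccc1
F7 | step 5 | α-phenylseleno derivative of F6 | CC(C)(C)[Si](C)(C)OCC[C@@H]1C(C)(C)[C@H](Br)CC[C@@]1(C)CC([Se]c1ccccc1)S(=O)(=O)c1ccccc1
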